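**Retrosynthetic overview**

- The strategy rests on the acyclic C8–C8' bond. Its two adjacent CH stereocentres carry, at C8, the C9H2OAc arm and the guaiacyl C7H2, and at C8', the C9'H3 arm and the syringyl C7'H2. The two benzene rings are bought and no ring is built.
- Target 21 comes from bis-benzyl ether 20 by hydrogenolysis. The C9H2OAc arm is traced back to an E-propenyl group (C=C cleavage, reduction, acetylation) and the C9'H3 arm to a carboxyl group (reduction, mesylation, hydride displacement), which leads to acid 13.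
- Acid 13 comes from allylic ester 9 by an Ireland–Claisen rearrangement through silyl ketene acetal 11. This step makes the C8–C8' bond and both stereocentres from a single carbinol centre.
- Ester 9 is assembled from alcohol 4 (cross metathesis of O-benzyl eugenol 2 with (S)-but-3-en-2-ol 3) and acid 8 (from sinapic acid 5).

Key step: step 7

Remark: lignan numbering is used (C7–C9 for the guaiacyl half, C7'–C9' for the syringyl half). Both phenols are carried as benzyl ethers, and (S)-but-3-en-2-ol is assumed to be purchasable in high enantiomeric purity.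

**Route**

Step 1
Reactants: 1 eugenol
Product: 2 4-allyl-1-(benzyloxy)-2-methoxybenzene
Conditions: BnBr, K2CO3, acetone, reflux
Reagents that add atoms: benzyl bromide, BrCc1ccccc1
Why: Williamson ether synthesis on the phenoxide (SN2 at the benzylic carbon); the mild carbonate base should leave the allyl group unisomerised.

Step 2
Reactants: 2 4-allyl-1-(benzyloxy)-2-methoxybenzene (2 equiv); 3 (S)-but-3-en-2-ol
Product: 4 (2S,3E)-5-[4-(benzyloxy)-3-methoxyphenyl]pent-3-en-2-ol
Conditions: second-generation Grubbs catalyst (H2IMes)(PCy3)Cl2Ru=CHPh (5 mol %), 1,4-benzoquinone (10 mol %), CH2Cl2, 40 °C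
Reagents that add atoms: none
Why: Olefin cross metathesis between a fast-dimerising allylarene and a slowly dimerising secondary allylic alcohol should be cross-selective, with secondary metathesis equilibrating towards the E alkene; the carbinol centre is not touched and benzoquinone suppresses Ru–H double-bond migration.

Step 3
Reactants: 5 sinapic acid
Product: 6 3-(4-hydroxy-3,5-dimethoxyphenyl)propanoic acid
Conditions: H2 (1 atm), 10% Pd/C, MeOH, rt
Reagents that add atoms: none
Why: Heterogeneous catalytic hydrogenation saturates the cinnamic C=C bond while arene, phenol and acid stay intact; it is done before any benzyl group is present.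

Step 4
Reactants: 6 3-(4-hydroxy-3,5-dimethoxyphenyl)propanoic acid
Product: 7 benzyl 3-[4-(benzyloxy)-3,5-dimethoxyphenyl]propanoate
Conditions: BnBr (2.5 equiv), K2CO3, DMF, 60 °C
Reagents that add atoms: benzyl bromide, BrCc1ccccc1
Why: Exhaustive O-alkylation (Williamson etherification of the hindered phenoxide together with carboxylate alkylation) avoids any need to differentiate the two acidic groups.

Step 5
Reactants: 7 benzyl 3-[4-(benzyloxy)-3,5-dimethoxyphenyl]propanoate
Product: 8 3-[4-(benzyloxy)-3,5-dimethoxyphenyl]propanoic acid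
Conditions: LiOH·H2O, THF/MeOH/H2O, rt; then 1 M HCl
Reagents that add atoms: lithium hydroxide, [Li+].[OH-]
Why: Saponification by acyl–oxygen cleavage removes only the benzyl ester, the aryl benzyl ether being inert to hydroxide.

Step 6
Reactants: 4 (2S,3E)-5-[4-(benzyloxy)-3-methoxyphenyl]pent-3-en-2-ol; 8 3-[4-(benzyloxy)-3,5-dimethoxyphenyl]propanoic acid
Product: 9 (2S,3E)-5-[4-(benzyloxy)-3-methoxyphenyl]pent-3-en-2-yl 3-[4-(benzyloxy)-3,5-dimethoxyphenyl]propanoate
Conditions: DCC, DMAP (cat.), CH2Cl2, 0 °C → rt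
Reagents that add atoms: none
Why: Steglich esterification activates the acid (O-acylisourea, then acylpyridinium) and the alcohol oxygen acts as nucleophile, so the carbinol C–O bond is never broken and the S centre is retained without allylic transposition.

Step 7
Reactants: 9 (2S,3E)-5-[4-(benzyloxy)-3-methoxyphenyl]pent-3-en-2-yl 3-[4-(benzyloxy)-3,5-dimethoxyphenyl]propanoate
Product: 13 (2R,3R,4E)-2-[4-(benzyloxy)-3,5-dimethoxybenzyl]-3-[4-(benzyloxy)-3-methoxybenzyl]hex-4-enoic acid, via lithium ester enolate 10 (not isolated), via E-silyl ketene acetal 11 (not isolated), via trimethylsilyl ester 12 (not isolated)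
Conditions: LiN(iPr)2 (from nBuLi, iPr2NH), THF, −78 °C, slow addition of 9; Me3SiCl, −78 °C → rt, then 55 °C; 1 M HCl
Reagents that add atoms: none
Why: Ireland–Claisen rearrangement: LiN(iPr)2 in THF without polar cosolvent removes an α-proton of 9 through a closed, lithium-bridged transition state to give enolate 10 with the syringyl CH2 cis to the allylic oxygen, and O-silylation fixes this geometry as the (E)-silyl ketene acetal 11. On warming, 11 should undergo a concerted suprafacial [3,3]-sigmatropic shift in which the C8–C8' bond forms between the ketene acetal carbon and the alkene carbon bearing the guaiacyl CH2 while the allylic C–O bond breaks, giving silyl ester 12 and, after acidic hydrolysis, acid 13; the closest known reaction type is the ester enolate Claisen rearrangement of secondary (E)-allylic alkanoates with 1,3-chirality transfer. No ring is closed, the six-membered chair being a transition state only. Both new stereocentres are set here: the carbinol methyl takes the equatorial position of the chair, so the S carbinol decides which alkene face and which ketene acetal face are joined, the equatorial guaiacyl CH2 (from the E alkene) and the axial syringyl CH2 (from the E ketene acetal) then give the anti (2R,3R) acid, and the carbinol centre itself is consumed as the E-propenyl group. The step needs a single ketene acetal geometry and a chair instead of a boat; kinetic enolisation at −78 °C with the ester added slowly to excess base secures the first, and the equatorial preference of the methyl group and of the E-alkene substituent secures the second.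

Step 8
Reactants: 13 (2R,3R,4E)-2-[4-(benzyloxy)-3,5-dimethoxybenzyl]-3-[4-(benzyloxy)-3-methoxybenzyl]hex-4-enoic acid
Product: 14 (2R,3R,4E)-2-[4-(benzyloxy)-3,5-dimethoxybenzyl]-3-[4-(benzyloxy)-3-methoxybenzyl]hex-4-en-1-ol
Conditions: LiAlH4, THF, 0 °C → reflux; aqueous NaOH work-up
Reagents that add atoms: none
Why: Hydride reduction of the carboxylate to the primary alcohol; the α-centre is safe because the carboxylate salt does not enolise, and the alkene and benzyl ethers are inert.

Step 9
Reactants: 14 (2R,3R,4E)-2-[4-(benzyloxy)-3,5-dimethoxybenzyl]-3-[4-(benzyloxy)-3-methoxybenzyl]hex-4-en-1-ol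
Product: 15 (2R,3R,4E)-2-[4-(benzyloxy)-3,5-dimethoxybenzyl]-3-[4-(benzyloxy)-3-methoxybenzyl]hex-4-en-1-yl methanesulfonate
Conditions: MsCl, Et3N, CH2Cl2, 0 °C
Reagents that add atoms: methanesulfonyl chloride, CS(=O)(=O)Cl
Why: Sulfonylation of the primary alcohol turns the oxygen into a leaving group without touching either stereocentre.

Step 10
Reactants: 15 (2R,3R,4E)-2-[4-(benzyloxy)-3,5-dimethoxybenzyl]-3-[4-(benzyloxy)-3-methoxybenzyl]hex-4-en-1-yl methanesulfonate
Product: 16 (2E,4S,5R)-4-[4-(benzyloxy)-3-methoxybenzyl]-6-[4-(benzyloxy)-3,5-dimethoxyphenyl]-5-methylhex-2-ene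
Conditions: LiEt3BH, THF, 0 °C → rt
Reagents that add atoms: none
Why: SN2 displacement of the primary mesylate by the strongly nucleophilic triethylborohydride tolerates the β-branching and creates the C9' methyl group; only the descriptor at the guaiacyl-bearing centre changes, not its geometry.

Step 11
Reactants: 16 (2E,4S,5R)-4-[4-(benzyloxy)-3-methoxybenzyl]-6-[4-(benzyloxy)-3,5-dimethoxyphenyl]-5-methylhex-2-ene
Product: 18 (2S,3R)-2-[4-(benzyloxy)-3-methoxybenzyl]-4-[4-(benzyloxy)-3,5-dimethoxyphenyl]-3-methylbutanal, via vicinal diol 17 (not isolated)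
Conditions: OsO4 (2 mol %), NaIO4 (4 equiv), 2,6-lutidine, 1,4-dioxane/H2O 3:1, rt; crude aldehyde used at once
Reagents that add atoms: osmium tetroxide, O=[Os](=O)(=O)=O (delivers the oxygen, regenerated by the periodate); sodium periodate, [Na+].[O-]I(=O)(=O)=O
Why: Lemieux–Johnson oxidation: syn-dihydroxylation of the only alkene followed by periodate glycol cleavage releases acetaldehyde and leaves the C9 aldehyde, with lutidine buffering the medium so that the α-stereocentre (C8) should survive the short exposure.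

Step 12
Reactants: 18 (2S,3R)-2-[4-(benzyloxy)-3-methoxybenzyl]-4-[4-(benzyloxy)-3,5-dimethoxyphenyl]-3-methylbutanal
Product: 19 (2S,3R)-2-[4-(benzyloxy)-3-methoxybenzyl]-4-[4-(benzyloxy)-3,5-dimethoxyphenyl]-3-methylbutan-1-ol
Conditions: NaBH4, MeOH, 0 °C
Reagents that add atoms: none
Why: Immediate borohydride reduction of the aldehyde removes the epimerisable α-CH–C=O arrangement and gives the C9 primary alcohol.

Step 13
Reactants: 19 (2S,3R)-2-[4-(benzyloxy)-3-methoxybenzyl]-4-[4-(benzyloxy)-3,5-dimethoxyphenyl]-3-methylbutan-1-ol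
Product: 20 (2S,3R)-2-[4-(benzyloxy)-3-methoxybenzyl]-4-[4-(benzyloxy)-3,5-dimethoxyphenyl]-3-methylbutyl acetate
Conditions: Ac2O, pyridine, DMAP (cat.), CH2Cl2, rt
Reagents that add atoms: acetic anhydride, CC(=O)OC(C)=O
Why: Nucleophile-catalysed acylation of the only free hydroxyl group; both phenols are still masked, so no aryl acetate can form.

Step 14
Reactants: 20 (2S,3R)-2-[4-(benzyloxy)-3-methoxybenzyl]-4-[4-(benzyloxy)-3,5-dimethoxyphenyl]-3-methylbutyl acetate
Product: 21 (2S,3R)-2-(4-hydroxy-3-methoxybenzyl)-4-(4-hydroxy-3,5-dimethoxyphenyl)-3-methylbutyl acetate (CID53359578; 8S,8'R)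
Conditions: H2 (1 atm), 10% Pd/C, EtOAc, rt
Reagents that add atoms: none
Why: Catalytic hydrogenolysis cleaves both benzylic C–O bonds of the aryl benzyl ethers under neutral conditions, which should leave the alkyl acetate, the methyl ethers and both stereocentres unchanged.

**Compound list**

1 | eugenol | C=CCc1ccc(O)c(OC)c1 | starting material
2 | 4-allyl-1-(benzyloxy)-2-methoxybenzene | C=CCc1ccc(OCc2ccccc2)c(OC)c1 | intermediate
3 | (S)-but-3-en-2-ol | C[C@H](O)C=C | starting material
4 | (2S,3E)-5-[4-(benzyloxy)-3-methoxyphenyl]pent-3-en-2-ol | C[C@H](O)/C=C/Cc1ccc(OCc2ccccc2)c(OC)c1 | intermediate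
5 | sinapic acid | COc1cc(/C=C/C(=O)O)cc(OC)c1O | starting material
6 | 3-(4-hydroxy-3,5-dimethoxyphenyl)propanoic acid | COc1cc(CCC(=O)O)cc(OC)c1O | intermediate
7 | benzyl 3-[4-(benzyloxy)-3,5-dimethoxyphenyl]propanoate | COc1cc(CCC(=O)OCc2ccccc2)cc(OC)c1OCc1ccccc1 | intermediate
8 | 3-[4-(benzyloxy)-3,5-dimethoxyphenyl]propanoic acid | O=C(O)CCc1cc(OC)c(OCc2ccccc2)c(OC)c1 | intermediate
9 | (2S,3E)-5-[4-(benzyloxy)-3-methoxyphenyl]pent-3-en-2-yl 3-[4-(benzyloxy)-3,5-dimethoxyphenyl]propanoate | C[C@H](OC(=O)CCc1cc(OC)c(OCc2ccccc2)c(OC)c1)/C=C/Cc1ccc(OCc2ccccc2)c(OC)c1 | intermediate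
10 | lithium enolate of 9 (syringyl CH2 cis to the allylic oxygen) | [Li+].C[C@H](O/C([O-])=C\Cc1cc(OC)c(OCc2ccccc2)c(OC)c1)/C=C/Cc1ccc(OCc2ccccc2)c(OC)c1 | intermediate (not isolated)
11 | (E)-trimethylsilyl ketene acetal of 9 (OSiMe3 trans to the syringyl CH2) | C[C@H](O/C(O[Si](C)(C)C)=C\Cc1cc(OC)c(OCc2ccccc2)c(OC)c1)/C=C/Cc1ccc(OCc2ccccc2)c(OC)c1 | intermediate (not isolated)
12 | trimethylsilyl (2R,3R,4E)-2-[4-(benzyloxy)-3,5-dimethoxybenzyl]-3-[4-(benzyloxy)-3-methoxybenzyl]hex-4-enoate | COc1cc(C[C@H](/C=C/C)[C@H](C(=O)O[Si](C)(C)C)Cc2cc(OC)c(OCc3ccccc3)c(OC)c2)ccc1OCc1ccccc1 | intermediate (not isolated)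
13 | (2R,3R,4E)-2-[4-(benzyloxy)-3,5-dimethoxybenzyl]-3-[4-(benzyloxy)-3-methoxybenzyl]hex-4-enoic acid | COc1cc(C[C@H](/C=C/C)[C@H](C(=O)O)Cc2cc(OC)c(OCc3ccccc3)c(OC)c2)ccc1OCc1ccccc1 | intermediate
14 | (2R,3R,4E)-2-[4-(benzyloxy)-3,5-dimethoxybenzyl]-3-[4-(benzyloxy)-3-methoxybenzyl]hex-4-en-1-ol | COc1cc(C[C@H](/C=C/C)[C@H](CO)Cc2cc(OC)c(OCc3ccccc3)c(OC)c2)ccc1OCc1ccccc1 | intermediate
15 | (2R,3R,4E)-2-[4-(benzyloxy)-3,5-dimethoxybenzyl]-3-[4-(benzyloxy)-3-methoxybenzyl]hex-4-en-1-yl methanesulfonate | COc1cc(C[C@H](/C=C/C)[C@H](COS(C)(=O)=O)Cc2cc(OC)c(OCc3ccccc3)c(OC)c2)ccc1OCc1ccccc1 | intermediate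
16 | (2E,4S,5R)-4-[4-(benzyloxy)-3-methoxybenzyl]-6-[4-(benzyloxy)-3,5-dimethoxyphenyl]-5-methylhex-2-ene | COc1cc(C[C@H](/C=C/C)[C@H](C)Cc2cc(OC)c(OCc3ccccc3)c(OC)c2)ccc1OCc1ccccc1 | intermediate
17 | (4S,5R)-4-[4-(benzyloxy)-3-methoxybenzyl]-6-[4-(benzyloxy)-3,5-dimethoxyphenyl]-5-methylhexane-2,3-diol (both syn-addition diastereomers at C2/C3) | COc1cc(C[C@H](C(O)C(C)O)[C@H](C)Cc2cc(OC)c(OCc3ccccc3)c(OC)c2)ccc1OCc1ccccc1 | intermediate (not isolated)
18 | (2S,3R)-2-[4-(benzyloxy)-3-methoxybenzyl]-4-[4-(benzyloxy)-3,5-dimethoxyphenyl]-3-methylbutanal | COc1cc(C[C@H](C=O)[C@H](C)Cc2cc(OC)c(OCc3ccccc3)c(OC)c2)ccc1OCc1ccccc1 | intermediate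
19 | (2S,3R)-2-[4-(benzyloxy)-3-methoxybenzyl]-4-[4-(benzyloxy)-3,5-dimethoxyphenyl]-3-methylbutan-1-ol | COc1cc(C[C@H](CO)[C@H](C)Cc2cc(OC)c(OCc3ccccc3)c(OC)c2)ccc1OCc1ccccc1 | intermediate
20 | (2S,3R)-2-[4-(benzyloxy)-3-methoxybenzyl]-4-[4-(benzyloxy)-3,5-dimethoxyphenyl]-3-methylbutyl acetate | COc1cc(C[C@H](COC(C)=O)[C@H](C)Cc2cc(OC)c(OCc3ccccc3)c(OC)c2)ccc1OCc1ccccc1 | intermediate
21 | (2S,3R)-2-(4-hydroxy-3-methoxybenzyl)-4-(4-hydroxy-3,5-dimethoxyphenyl)-3-methylbutyl acetate | COc1cc(C[C@H](COC(C)=O)[C@H](C)Cc2cc(OC)c(O)c(OC)c2)ccc1O | target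

**Step count**

Total: 14 steps. Longest linear sequence: 12 steps (sinapic acid 5 to target 21 through steps 3–14).

**Steps most likely to fail**

1. Step 7. The ketene acetal geometry may be partly lost, either through non-selective enolisation or through proton exchange between the enolate and unreacted ester. A boat transition state may also compete. Either process would deliver the C8' epimer, and Claisen self-condensation of the enolate would lower the throughput.
Fallback (Eschenmoser–Claisen, in which the ketene acetal geometry is fixed thermodynamically): it sets out from acid 8 and alcohol 4. Acid 8 is condensed with dimethylamine under carbodiimide coupling to 3-[4-(benzyloxy)-3,5-dimethoxyphenyl]-N,N-dimethylpropanamide F1. O-Methylation with Me3OBF4 in CH2Cl2 gives the methyl imidate tetrafluoroborate F2, and NaOMe in MeOH converts it into the amide dimethyl acetal F3. Heating F3 with alcohol 4 in xylene at about 140 °C exchanges a methoxy group for the allylic alkoxide and expels methanol to form the ketene N,O-acetal F4. In F4 the syringyl CH2 should lie cis to the allylic oxygen, because the alternative geometry suffers allylic 1,3-strain against the NMe2 group. The same chair rearrangement then gives (2R,3R,4E)-2-[4-(benzyloxy)-3,5-dimethoxybenzyl]-3-[4-(benzyloxy)-3-methoxybenzyl]-N,N-dimethylhex-4-enamide F5. Reduction of this tertiary amide with LiH2NBH3 in THF gives the primary alcohol, and the route is rejoined at compound 14.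

2. Step 2. Ruthenium hydride species may move the allyl double bond into conjugation with the arene or isomerise the allylic alcohol to the methyl ketone. The E selectivity may also be incomplete, and any Z alkene would be carried through the rearrangement to the C8 epimer.
Fallback (geometry set by a conjugated acceptor, carbinol set by reagent control): it sets out from compound 2. Cross metathesis of 2 with but-3-en-2-one under the same ruthenium catalyst should give the conjugated (3E)-5-[4-(benzyloxy)-3-methoxyphenyl]pent-3-en-2-one F6 with a strong preference for the E isomer. Corey–Bakshi–Shibata reduction with (R)-2-methyl-CBS-oxazaborolidine and catecholborane in toluene at −78 °C should then deliver the S carbinol by 1,2-reduction. The route is rejoined at compound 4.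

3. Step 11. The aldehyde may epimerise at its α-carbon (C8) by enolisation in the buffered aqueous medium. Slow dihydroxylation of the hindered disubstituted alkene would lengthen that exposure and could allow oxidation of the electron-rich rings.
Fallback (ozonolysis with reductive work-up, no free aldehyde handled): it sets out from compound 16. Ozone in CH2Cl2 at −78 °C, dosed against an indicator dye so that addition stops when the alkene is consumed, gives the secondary ozonide F7. Methanol and NaBH4 are added to the same flask, and the ozonide is reduced directly to the primary alcohol. The route is rejoined at compound 19.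

**Further compounds**

F1 | step 7 | 3-[4-(benzyloxy)-3,5-dimethoxyphenyl]-N,N-dimethylpropanamide | CN(C)C(=O)CCc1cc(OC)c(OCc2ccccc2)c(OC)c1
F2 | step 7 | {3-[4-(benzyloxy)-3,5-dimethoxyphenyl]-1-methoxypropylidene}dimethylammonium tetrafluoroborate | COC(CCc1cc(OC)c(OCc2ccccc2)c(OC)c1)=[N+](C)C.F[B-](F)(F)F
F3 | step 7 | 3-[4-(benzyloxy)-3,5-dimethoxyphenyl]-1,1-dimethoxy-N,N-dimethylpropan-1-amine | COC(CCc1cc(OC)c(OCc2ccccc2)c(OC)c1)(OC)N(C)C
F4 | step 7 | ketene N,O-acetal from F3 and 4 (syringyl CH2 cis to the allylic oxygen) | C[C@H](O/C(N(C)C)=C\Cc1cc(OC)c(OCc2ccccc2)c(OC)c1)/C=C/Cc1ccc(OCc2ccccc2)c(OC)c1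
F5 | step 7 | (2R,3R,4E)-2-[4-(benzyloxy)-3,5-dimethoxybenzyl]-3-[4-(benzyloxy)-3-methoxybenzyl]-N,N-dimethylhex-4-enamide | COc1cc(C[C@H](/C=C/C)[C@H](C(=O)N(C)C)Cc2cc(OC)c(OCc3ccccc3)c(OC)c2)ccc1OCc1ccccc1
F6 | step 2 | (3E)-5-[4-(benzyloxy)-3-methoxyphenyl]pent-3-en-2-one | CC(=O)/C=C/Cc1ccc(OCc2ccccc2)c(OC)c1
F7 | step 11 | 3-methyl-5-{(2S,3R)-1-[4-(benzyloxy)-3-methoxyphenyl]-4-[4-(benzyloxy)-3,5-dimethoxyphenyl]-3-methylbutan-2-yl}-1,2,4-trioxolane | COc1cc(C[C@H](C2OOC(C)O2)[C@H](C)Cc2cc(OC)c(OCc3ccccc3)c(OC)c2)ccc1OCc1ccccc1
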